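## Retrosynthetic overview

1. Structural feature: let C4 = C(=CH2), C5(H)/C10(CH3) = ring fusion, C8 = CH(CH3), C9 = C(CH3)(C15H2–quinone), ring A = C1–C5/C10 and ring B = C5–C10. All four stereocentres (C5, C10, C9, C8) are then neighbouring atoms of ring B, so ring B is read as a hydrogenated C6=C7 cyclohexene, a Diels–Alder retron.
2. Endgame cuts: the C15–quinone bond comes from reductive alkylation of 2-hydroxy-5-methoxy-1,4-benzoquinone by the C15 aldehyde. C4=CH2 comes from a C4 ketone. The C9 methyl comes from the formyl group that activated the dienophile.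
3. Key cut: C5–C10 and C8–C9 are opened together. This gives acyclic trienal 16, made up of the (E,E)-diene C5–C8, the tetrasubstituted enal C9=C10 and the chain C1–C4 with a (4R)-silyloxy group.
4. Trienal: the C9=C10 geometry comes from syn-methylcupration/iodination of a tethered 2-ynoate (ester = C15, iodide → CHO). C4 comes from asymmetric allylboration of sorbaldehyde.
5. Ring order: rings A and B form in one operation (step 11). The quinone ring is bought and attached last.

Key step: step 11

Assumption: the SMILES is taken at face value, that is 5α-H, 8β-, 9β- and 10β-methyl, C15 α, trans-decalin. α/β refer to the drawing with the C10 methyl up. TBS = tert-butyldimethylsilyl and TBDPS = tert-butyldiphenylsilyl.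

## Route

Step 1
Reactants: 1 (2E,4E)-hexa-2,4-dienal (sorbaldehyde)
Product: 3 (4R,5E,7E)-nona-1,5,7-trien-4-ol, via diisopinocampheylborinate 2 (not isolated)
Conditions: B-allyldiisopinocampheylborane derived from (−)-α-pinene, Et2O, −78 °C; then NaOH, H2O2, 0 °C to rt
Reagents that add atoms: B-allyldiisopinocampheylborane, C=CCB([C@H]1C[C@H]2C[C@H](C2(C)C)[C@@H]1C)[C@H]1C[C@H]2C[C@H](C2(C)C)[C@@H]1C
Why: Brown asymmetric allylboration through a closed chair transition state adds 1,2 and leaves the diene alone, and since the antipodal reagent is known to turn enals into (S)-carbinols, the (−)-α-pinene series should set C4 as R.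

Step 2
Reactants: 3 (4R,5E,7E)-nona-1,5,7-trien-4-ol
Product: 4 (4R,5E,7E)-4-(tert-butyldimethylsilyloxy)nona-1,5,7-triene
Conditions: TBSCl, imidazole, DMF, rt
Reagents that add atoms: tert-butyldimethylsilyl chloride, CC(C)(C)[Si](C)(C)Cl
Why: Imidazole-promoted silylation runs under non-acidic conditions, spares the ionisable dienyl carbinol and installs the bulky group that later steers the cycloaddition, with C4 untouched.

Step 3
Reactants: 4 (4R,5E,7E)-4-(tert-butyldimethylsilyloxy)nona-1,5,7-triene
Product: 6 (4R,5E,7E)-4-(tert-butyldimethylsilyloxy)nona-5,7-dien-1-ol, via B-alkyl-9-BBN adduct 5 (not isolated)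
Conditions: 9-BBN, THF, 0 °C to rt; then NaOH, H2O2, 0 °C
Reagents that add atoms: hydrogen peroxide, OO (oxygen at C1); 9-borabicyclo[3.3.1]nonane, C1CC2CCCC(C1)B2 (boron held only in 5)
Why: In this hydroboration–oxidation, 9-BBN attacks the monosubstituted C1=C2 alkene anti-Markovnikov far faster than the conjugated 1,2-disubstituted diene, and alkaline peroxide then replaces boron by hydroxyl.

Step 4
Reactants: 6 (4R,5E,7E)-4-(tert-butyldimethylsilyloxy)nona-5,7-dien-1-ol
Product: 7 (4R,5E,7E)-4-(tert-butyldimethylsilyloxy)-1-iodonona-5,7-diene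
Conditions: PPh3, imidazole, I2, CH2Cl2, 0 °C
Reagents that add atoms: iodine, II
Why: In this Appel-type (Garegg–Samuelsson) iodination, iodide displaces the primary oxyphosphonium salt by SN2 while imidazole keeps the medium non-acidic for the dienylic silyl ether.

Step 5
Reactants: 7 (4R,5E,7E)-4-(tert-butyldimethylsilyloxy)-1-iodonona-5,7-diene
Product: 8 (6R,7E,9E)-6-(tert-butyldimethylsilyloxy)undeca-7,9-dien-1-yne
Conditions: LiC≡CH·H2NCH2CH2NH2, DMSO/THF, 0 °C to rt
Reagents that add atoms: lithium acetylide–ethylenediamine complex, [Li+].[C-]#C.NCCN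
Why: This is an SN2 alkynylation of an unhindered primary iodide, and putting the tether on the alkyne partner means that no alkyl-lithium or alkyl-copper species must be made five atoms from the diene, where 5-exo carbometallation onto C5 would threaten.

Step 6
Reactants: 8 (6R,7E,9E)-6-(tert-butyldimethylsilyloxy)undeca-7,9-dien-1-yne
Product: 10 ethyl (7R,8E,10E)-7-(tert-butyldimethylsilyloxy)dodeca-8,10-dien-2-ynoate, via lithium acetylide 9 (not isolated)
Conditions: n-BuLi, THF, −78 °C; then ClCO2Et, −78 °C to 0 °C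
Reagents that add atoms: ethyl chloroformate, CCOC(=O)Cl; n-butyllithium, [Li]CCCC (lithium held only in 9)
Why: Deprotonation of the terminal alkyne and C-acylation of the acetylide with a chloroformate is the standard entry to 2-ynoates and brings in C15.

Step 7
Reactants: 10 ethyl (7R,8E,10E)-7-(tert-butyldimethylsilyloxy)dodeca-8,10-dien-2-ynoate
Product: 12 ethyl (2E,7R,8E,10E)-7-(tert-butyldimethylsilyloxy)-2-iodo-3-methyldodeca-2,8,10-trienoate, via alkenyl(methyl)cuprate 11 (not isolated)
Conditions: MeLi (2 equiv), CuI, THF, 0 °C; add 10, −78 °C; then I2 in THF, −78 °C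
Reagents that add atoms: lithium dimethylcuprate, [Li+].C[Cu-]C (C10 methyl); iodine, II
Why: Syn-carbocupration of the 2-ynoate by the Gilman reagent puts CH3 on C10 and copper on C9 on the same side, and iodinolysis at −78 °C, before the cuprate can equilibrate through the allenolate, goes with retention, so iodine ends cis to the C10 methyl and the ester (C15) cis to the tether.

Step 8
Reactants: 12 ethyl (2E,7R,8E,10E)-7-(tert-butyldimethylsilyloxy)-2-iodo-3-methyldodeca-2,8,10-trienoate
Product: 13 (2E,7R,8E,10E)-7-(tert-butyldimethylsilyloxy)-2-iodo-3-methyldodeca-2,8,10-trien-1-ol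
Conditions: i-Bu2AlH (2.2 equiv), CH2Cl2, −78 °C
Reagents that add atoms: none
Why: i-Bu2AlH reduces the conjugated ester 1,2 to the allylic alcohol, while the alkenyl iodide, diene, silyl ether and alkene geometry are unaffected.

Step 9
Reactants: 13 (2E,7R,8E,10E)-7-(tert-butyldimethylsilyloxy)-2-iodo-3-methyldodeca-2,8,10-trien-1-ol
Product: 14 (2E,7R,8E,10E)-7-(tert-butyldimethylsilyloxy)-1-(tert-butyldiphenylsilyloxy)-2-iodo-3-methyldodeca-2,8,10-triene
Conditions: TBDPSCl, imidazole, DMF, rt
Reagents that add atoms: tert-butyldiphenylsilyl chloride, CC(C)(C)[Si](Cl)(c1ccccc1)c1ccccc1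
Why: TBDPS is chosen for C15–O in this silylation of the primary allylic alcohol because it tolerates t-BuLi, Me2AlCl and BF3/thiol, cannot migrate or be reduced as an acyl group could, and is later told apart from the C4 TBS ether by its far slower acid solvolysis.

Step 10
Reactants: 14 (2E,7R,8E,10E)-7-(tert-butyldimethylsilyloxy)-1-(tert-butyldiphenylsilyloxy)-2-iodo-3-methyldodeca-2,8,10-triene
Product: 16 (2E,7R,8E,10E)-7-(tert-butyldimethylsilyloxy)-2-[(tert-butyldiphenylsilyloxy)methyl]-3-methyldodeca-2,8,10-trienal, via alkenyllithium 15 (not isolated)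
Conditions: t-BuLi (2.1 equiv), Et2O, −78 °C; then DMF, −78 °C; then H2O
Reagents that add atoms: N,N-dimethylformamide, CN(C)C=O; tert-butyllithium, [Li]C(C)(C)C (lithium held only in 15)
Why: Iodine–lithium exchange of an alkenyl iodide is fast at −78 °C and retentive, so formylation of the configurationally stable alkenyllithium with DMF gives the enal with CHO cis to the C10 methyl and trans to the tether.

Step 11
Reactants: 16 (2E,7R,8E,10E)-7-(tert-butyldimethylsilyloxy)-2-[(tert-butyldiphenylsilyloxy)methyl]-3-methyldodeca-2,8,10-trienal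
Product: 17 trans-octal-6-ene aldehyde (4α-OTBS; 5α-H; 8β-CH3; 9β-CHO; 9α-CH2OTBDPS; 10β-CH3; C6=C7)
Conditions: Me2AlCl (1.5 equiv), CH2Cl2, −78 °C to 0 °C
Reagents that add atoms: none
Why: Me2AlCl binds the formyl oxygen, lowers the LUMO of the C9=C10 enal and sets off a concerted, asynchronous [4+2] cycloaddition with the s-cis C5=C6–C7=C8 diene; the closest known reaction type is the Lewis-acid-promoted type 1 intramolecular Diels–Alder reaction of 1,7,9-decatrienes with a terminal acceptor. Ring B (C5–C10) closes as the cyclohexene through the new C5–C10 and C8–C9 bonds, and ring A (C1–C5, C10) closes in the same event because the C1–C4 chain folds into a chair and spans C5···C10 in the anti, trans-fusing mode. Suprafacial addition transfers the alkene geometries: the (E,E)-diene places C4 and the C8 methyl cis on ring B, and the (2E)-enal places the C10 methyl cis to CHO and C1 cis to C15, which fixes C8 against C5 and C9 against C10. The step needs formyl-endo addition, and because CHO stands trans to the tether this mode is the same as the tether-anti mode, so the complexed carbonyl and the chain both lead to 5α-H/10β-CH3 and 8β-CH3/9β-CHO. The diene face is chosen by C4: the OTBS group takes the pseudo-equatorial site anti to the forming C5–C10 bond, since the axial site would nearly eclipse C6–H (A(1,3) strain) and meet the endo C10 methyl in a 1,3-diaxial contact, so (4R) is relayed to C5, C10, C9 and C8. Both oxygen substituents are weakly basic silyl ethers, which leaves the aldehyde as the site that holds the Lewis acid.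

Step 12
Reactants: 17 trans-octal-6-ene aldehyde
Product: 18 dithiolane of 17 (9β-(1,3-dithiolan-2-yl); otherwise as 17)
Conditions: HSCH2CH2SH, BF3·OEt2 (cat.), CH2Cl2, −40 °C to 0 °C
Reagents that add atoms: ethane-1,2-dithiol, SCCS
Why: This Lewis-acid-catalysed dithioacetalisation acts on the only carbonyl group, a non-enolisable neopentyl aldehyde, and the low temperature keeps both silyl ethers and C6=C7 intact.

Step 13
Reactants: 18 dithiolane of 17
Product: 19 trans-decalin bis-silyl ether (4α-OTBS; 5α-H; 8β,9β,10β-trimethyl; 9α-CH2OTBDPS)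
Conditions: NiCl2·6H2O, NaBH4 (large excess), MeOH/THF, 0 °C to rt
Reagents that add atoms: none
Why: Reductive desulfurisation with nickel boride made in situ (Mozingo-type reduction) turns the dithiolane carbon into the C9 methyl, and the same finely divided nickel hydrogenates the cis-disubstituted C6=C7 with H2 released from excess NaBH4, so no stereocentre is formed or touched.

Step 14
Reactants: 19 trans-decalin bis-silyl ether
Product: 20 4α-alcohol (5α-H; 8β,9β,10β-trimethyl; 9α-CH2OTBDPS)
Conditions: camphorsulfonic acid (cat.), MeOH/CH2Cl2, rt to 40 °C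
Reagents that add atoms: none
Why: Acid-catalysed methanolysis removes a TBS ether far faster than a TBDPS ether, and at this stage the molecule holds no alkene or other acid-sensitive group.

Step 15
Reactants: 20 4α-alcohol
Product: 21 4-ketone (trans-decalone; 5α-H; 8β,9β,10β-trimethyl; 9α-CH2OTBDPS)
Conditions: nPr4N[RuO4] (cat.), N-methylmorpholine N-oxide, 4 Å sieves, CH2Cl2, rt
Reagents that add atoms: none
Why: Ley–Griffith oxidation of the equatorial secondary alcohol is essentially neutral, so the now enolisable C5–H should not epimerise.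

Step 16
Reactants: 21 4-ketone
Product: 22 tert-butyldiphenylsilyl ether of 23 (4-methylidene; 5α-H; 8β,9β,10β-trimethyl; 9α-CH2OTBDPS)
Conditions: Zn, CH2Br2, TiCl4, THF/CH2Cl2, 0 °C to rt
Reagents that add atoms: dibromomethane, BrCBr
Why: Lombardo methylenation uses a non-basic gem-dimetallic CH2 reagent suited to enolisable ketones, so C5 should keep its configuration although the cis-decalone would relieve the 1,3-diaxial C8/C10 methyl contact.

Step 17
Reactants: 22 tert-butyldiphenylsilyl ether of 23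
Product: 23 [(1R,2S,4aS,8aS)-1,2,8a-trimethyl-5-methylidenedecahydronaphthalen-1-yl]methanol
Conditions: n-Bu4NF, THF, 50 °C
Reagents that add atoms: none
Why: Fluoride cleaves the Si–O bond, warming compensates for the neopentyl surroundings, and the exocyclic alkene is inert to fluoride.

Step 18
Reactants: 23 [(1R,2S,4aS,8aS)-1,2,8a-trimethyl-5-methylidenedecahydronaphthalen-1-yl]methanol
Product: 24 (1R,2S,4aS,8aS)-1,2,8a-trimethyl-5-methylidenedecahydronaphthalene-1-carbaldehyde
Conditions: nPr4N[RuO4] (cat.), N-methylmorpholine N-oxide, 4 Å sieves, CH2Cl2, rt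
Reagents that add atoms: none
Why: Ley–Griffith oxidation of the primary neopentyl alcohol stops at the aldehyde, which has no α-hydrogen and so can neither epimerise nor self-condense.

Step 19
Reactants: 25 2,5-dimethoxy-1,4-benzoquinone
Product: 26 2-hydroxy-5-methoxy-1,4-benzoquinone
Conditions: NaOH (1 equiv), H2O/THF, rt; then HCl
Reagents that add atoms: sodium hydroxide, [Na+].[OH-]
Why: Hydroxide adds and methoxide leaves at one vinylogous ester carbon (vinylogous saponification), and the electron-rich hydroxyquinone anion so formed resists a second exchange.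

Step 20
Reactants: 24 (1R,2S,4aS,8aS)-1,2,8a-trimethyl-5-methylidenedecahydronaphthalene-1-carbaldehyde; 26 2-hydroxy-5-methoxy-1,4-benzoquinone
Product: 28 2-hydroxy-5-methoxy-3-{[(1R,2S,4aS,8aS)-1,2,8a-trimethyl-5-methylidenedecahydronaphthalen-1-yl]methyl}cyclohexa-2,5-diene-1,4-dione (target), via alkylidene trione 27 (not isolated)
Conditions: L-proline (20 mol %), diethyl 2,6-dimethyl-1,4-dihydropyridine-3,5-dicarboxylate (1.2 equiv), CH2Cl2, rt to 40 °C
Reagents that add atoms: none
Why: In this organocatalytic three-component reductive alkylation, a proline-mediated Knoevenagel condensation of the vinylogous acid 26 through its nucleophilic C3 with the non-enolisable aldehyde 24 gives 27, which accepts hydride from the Hantzsch ester at C15 and tautomerises to the hydroxyquinone without touching any stereocentre.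

## Compound list

1 | (2E,4E)-hexa-2,4-dienal | C/C=C/C=C/C=O | starting material
2 | diisopinocampheylborinate of 3 | C=CC[C@@H](OB([C@H]1C[C@H]2C[C@H](C2(C)C)[C@@H]1C)[C@H]1C[C@H]2C[C@H](C2(C)C)[C@@H]1C)/C=C/C=C/C | intermediate
3 | (4R,5E,7E)-nona-1,5,7-trien-4-ol | C=CC[C@@H](O)/C=C/C=C/C | intermediate
4 | (4R,5E,7E)-4-(tert-butyldimethylsilyloxy)nona-1,5,7-triene | C=CC[C@@H](O[Si](C)(C)C(C)(C)C)/C=C/C=C/C | intermediate
5 | 9-[(4R,5E,7E)-4-(tert-butyldimethylsilyloxy)nona-5,7-dien-1-yl]-9-borabicyclo[3.3.1]nonane | C1CC2CCCC(C1)B2CCC[C@@H](O[Si](C)(C)C(C)(C)C)/C=C/C=C/C | intermediate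
6 | (4R,5E,7E)-4-(tert-butyldimethylsilyloxy)nona-5,7-dien-1-ol | OCCC[C@@H](O[Si](C)(C)C(C)(C)C)/C=C/C=C/C | intermediate
7 | (4R,5E,7E)-4-(tert-butyldimethylsilyloxy)-1-iodonona-5,7-diene | ICCC[C@@H](O[Si](C)(C)C(C)(C)C)/C=C/C=C/C | intermediate
8 | (6R,7E,9E)-6-(tert-butyldimethylsilyloxy)undeca-7,9-dien-1-yne | C#CCCC[C@@H](O[Si](C)(C)C(C)(C)C)/C=C/C=C/C | intermediate
9 | lithium acetylide of 8 | [Li]C#CCCC[C@@H](O[Si](C)(C)C(C)(C)C)/C=C/C=C/C | intermediate
10 | ethyl (7R,8E,10E)-7-(tert-butyldimethylsilyloxy)dodeca-8,10-dien-2-ynoate | CCOC(=O)C#CCCC[C@@H](O[Si](C)(C)C(C)(C)C)/C=C/C=C/C | intermediate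
11 | lithium methyl(alkenyl)cuprate, Cu on C9 cis to the C10 methyl | [Li+].CCOC(=O)/C([Cu-]C)=C(/C)CCC[C@@H](O[Si](C)(C)C(C)(C)C)/C=C/C=C/C | intermediate
12 | ethyl (2E,7R,8E,10E)-7-(tert-butyldimethylsilyloxy)-2-iodo-3-methyldodeca-2,8,10-trienoate | CCOC(=O)/C(I)=C(/C)CCC[C@@H](O[Si](C)(C)C(C)(C)C)/C=C/C=C/C | intermediate
13 | (2E,7R,8E,10E)-7-(tert-butyldimethylsilyloxy)-2-iodo-3-methyldodeca-2,8,10-trien-1-ol | OC/C(I)=C(/C)CCC[C@@H](O[Si](C)(C)C(C)(C)C)/C=C/C=C/C | intermediate
14 | TBDPS ether of 13 | CC(C)(C)[Si](c1ccccc1)(c1ccccc1)OC/C(I)=C(/C)CCC[C@@H](O[Si](C)(C)C(C)(C)C)/C=C/C=C/C | intermediate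
15 | alkenyllithium from 14 (Li in place of I, geometry kept) | CC(C)(C)[Si](c1ccccc1)(c1ccccc1)OC/C([Li])=C(/C)CCC[C@@H](O[Si](C)(C)C(C)(C)C)/C=C/C=C/C | intermediate
16 | (2E,7R,8E,10E)-7-(tert-butyldimethylsilyloxy)-2-[(tert-butyldiphenylsilyloxy)methyl]-3-methyldodeca-2,8,10-trienal | CC(C)(C)[Si](c1ccccc1)(c1ccccc1)OC/C(C=O)=C(/C)CCC[C@@H](O[Si](C)(C)C(C)(C)C)/C=C/C=C/C | intermediate
17 | trans-octal-6-ene aldehyde (4α-OTBS; 5α-H; 8β-CH3; 9β-CHO; 9α-CH2OTBDPS; 10β-CH3) | CC(C)(C)[Si](C)(C)O[C@@H]1CCC[C@@]2(C)[C@H]1C=C[C@H](C)[C@@]2(C=O)CO[Si](c1ccccc1)(c1ccccc1)C(C)(C)C | intermediate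
18 | 9β-(1,3-dithiolan-2-yl) analogue of 17 | CC(C)(C)[Si](C)(C)O[C@@H]1CCC[C@@]2(C)[C@H]1C=C[C@H](C)[C@@]2(C1SCCS1)CO[Si](c1ccccc1)(c1ccccc1)C(C)(C)C | intermediate
19 | trans-decalin bis-silyl ether (4α-OTBS; 8β,9β,10β-trimethyl; 9α-CH2OTBDPS) | CC(C)(C)[Si](C)(C)O[C@@H]1CCC[C@@]2(C)[C@H]1CC[C@H](C)[C@@]2(C)CO[Si](c1ccccc1)(c1ccccc1)C(C)(C)C | intermediate
20 | 4α-alcohol | O[C@@H]1CCC[C@@]2(C)[C@H]1CC[C@H](C)[C@@]2(C)CO[Si](c1ccccc1)(c1ccccc1)C(C)(C)C | intermediate
21 | 4-ketone (trans-decalone, 5α-H) | O=C1CCC[C@@]2(C)[C@H]1CC[C@H](C)[C@@]2(C)CO[Si](c1ccccc1)(c1ccccc1)C(C)(C)C | intermediate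
22 | TBDPS ether of 23 | C=C1CCC[C@@]2(C)[C@H]1CC[C@H](C)[C@@]2(C)CO[Si](c1ccccc1)(c1ccccc1)C(C)(C)C | intermediate
23 | [(1R,2S,4aS,8aS)-1,2,8a-trimethyl-5-methylidenedecahydronaphthalen-1-yl]methanol | C=C1CCC[C@@]2(C)[C@H]1CC[C@H](C)[C@@]2(C)CO | intermediate
24 | (1R,2S,4aS,8aS)-1,2,8a-trimethyl-5-methylidenedecahydronaphthalene-1-carbaldehyde | C=C1CCC[C@@]2(C)[C@H]1CC[C@H](C)[C@@]2(C)C=O | intermediate
25 | 2,5-dimethoxy-1,4-benzoquinone | COC1=CC(=O)C(OC)=CC1=O | starting material
26 | 2-hydroxy-5-methoxy-1,4-benzoquinone | COC1=CC(=O)C(O)=CC1=O | intermediate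
27 | alkylidene trione (C15=C3' geometry not defined; lost on reduction) | C=C1CCC[C@@]2(C)[C@H]1CC[C@H](C)[C@@]2(C)C=C1C(=O)C(=O)C=C(OC)C1=O | intermediate
28 | 2-hydroxy-5-methoxy-3-{[(1R,2S,4aS,8aS)-1,2,8a-trimethyl-5-methylidenedecahydronaphthalen-1-yl]methyl}cyclohexa-2,5-diene-1,4-dione | C=C1CCC[C@@]2(C)[C@H]1CC[C@H](C)[C@@]2(C)CC1=C(O)C(=O)C=C(OC)C1=O | target

## Step count and risks

Total step count: 20. Longest linear sequence: 19 (steps 1–18 and 20).

**Step 11.**
- What may go wrong:
  - Bond formation between a tetrasubstituted dienophile and the diene, which creates two adjacent quaternary carbons, may be too slow.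
  - Lewis-acid ionisation of the dienylic silyl ether may then compete.
  - The enal may isomerise geometrically before cycloaddition.
  - The endo/anti preference may erode.
- Fallback: keep the same cycloaddition but use a trisubstituted dienophile and add C15 afterwards.
  - Setting out from alkyne 8, Negishi methylalumination (Me3Al, Cp2ZrCl2, CH2Cl2) followed by n-BuLi and paraformaldehyde should give (2E,7R,8E,10E)-7-(tert-butyldimethylsilyloxy)-3-methyldodeca-2,8,10-trien-1-ol F1.
  - MnO2 then gives (2E,7R,8E,10E)-7-(tert-butyldimethylsilyloxy)-3-methyldodeca-2,8,10-trienal F2.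
  - Me2AlCl-promoted intramolecular Diels–Alder reaction in the same endo/anti mode gives the 9α-H octalin aldehyde F3.
  - Deprotonation with KN(SiMe3)2 forms the exocyclic enolate. Monomeric CH2O should attack it axially from the α face, opposite the 8β and 10β methyl groups, to give the 9α-hydroxymethyl aldehyde F4.
  - TBDPSCl/imidazole comes back to the route at 17.

**Step 20.**
- What may go wrong:
  - Condensation at the doubly neopentyl aldehyde may stall.
  - The Hantzsch ester may then be consumed in reducing the quinone.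
- Fallback: form the C15–aryl bond by carbonyl addition and build the quinone afterwards.
  - Setting out from 24, 3-lithio-1,2,4,5-tetramethoxybenzene (n-BuLi, THF) adds to give the benzylic carbinol F5 as either C15 epimer.
  - NaH, CS2 and MeI give the S-methyl xanthate F6.
  - Barton–McCombie deoxygenation (n-Bu3SnH, AIBN, toluene, reflux) gives the tetramethoxybenzyl decalin F7.
  - (NH4)2Ce(NO3)6 in MeCN/H2O gives the 3-alkyl-2,5-dimethoxy-1,4-benzoquinone F8.
  - KOH in MeOH/H2O followed by acid exchanges the methoxy group next to the alkyl chain and comes back to the route at 28.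

**Step 16.**
- What may go wrong:
  - Transfer of the methylene unit to the hindered C4 carbonyl may be slow.
  - Enolisation may then epimerise C5.
- Fallback: a two-stage Peterson olefination.
  - Setting out from 21, the weakly basic reagent from Me3SiCH2Li and CeCl3 (THF, −78 °C) should add from the α face to give the β-hydroxysilane F9.
  - KH in THF then eliminates the silanolate and comes back to the route at 22.

## Further compounds

F1 | step 11 | (2E,7R,8E,10E)-7-(tert-butyldimethylsilyloxy)-3-methyldodeca-2,8,10-trien-1-ol | OC/C=C(\C)CCC[C@@H](O[Si](C)(C)C(C)(C)C)/C=C/C=C/C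
F2 | step 11 | (2E,7R,8E,10E)-7-(tert-butyldimethylsilyloxy)-3-methyldodeca-2,8,10-trienal | O=C/C=C(\C)CCC[C@@H](O[Si](C)(C)C(C)(C)C)/C=C/C=C/C
F3 | step 11 | 9α-H octalin aldehyde (4α-OTBS; 5α-H; 8β-CH3; 9β-CHO; 10β-CH3; C6=C7) | CC(C)(C)[Si](C)(C)O[C@@H]1CCC[C@@]2(C)[C@H]1C=C[C@H](C)[C@@H]2C=O
F4 | step 11 | 9α-hydroxymethyl aldehyde (free C15–OH analogue of 17) | CC(C)(C)[Si](C)(C)O[C@@H]1CCC[C@@]2(C)[C@H]1C=C[C@H](C)[C@@]2(C=O)CO
F5 | step 20 | benzylic carbinol (C15 configuration not defined) | C=C1CCC[C@@]2(C)[C@H]1CC[C@H](C)[C@@]2(C)C(O)c1c(OC)c(OC)cc(OC)c1OC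
F6 | step 20 | S-methyl xanthate of F5 | C=C1CCC[C@@]2(C)[C@H]1CC[C@H](C)[C@@]2(C)C(OC(=S)SC)c1c(OC)c(OC)cc(OC)c1OC
F7 | step 20 | tetramethoxybenzyl decalin | C=C1CCC[C@@]2(C)[C@H]1CC[C@H](C)[C@@]2(C)Cc1c(OC)c(OC)cc(OC)c1OC
F8 | step 20 | 3-alkyl-2,5-dimethoxy-1,4-benzoquinone | C=C1CCC[C@@]2(C)[C@H]1CC[C@H](C)[C@@]2(C)CC1=C(OC)C(=O)C=C(OC)C1=O
F9 | step 16 | β-hydroxysilane (4β-OH; 4α-CH2SiMe3) | C[Si](C)(C)C[C@]1(O)CCC[C@@]2(C)[C@H]1CC[C@H](C)[C@@]2(C)CO[Si](c1ccccc1)(c1ccccc1)C(C)(C)C
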